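# Broussoflavonol B by acylketene annulation onto 2,4-diprenylphloroglucinol: synthesis design

## The problem

Broussoflavonol B (13) is an achiral 3-methoxyflavone. Benzo ring A is fused to pyranone ring C; ring B, a 3,4-dihydroxyphenyl group, sits on C2, a methyl ether on C3, hydroxyls on C5 and C7, and prenyl (3-methylbut-2-enyl) groups on C6 and C8. There is no stereocenter and no alkene geometry to set, so the task is one of regiochemistry and chemoselectivity only. Ring A is a hexasubstituted benzene: ring C must be closed onto a fully substituted phloroglucinol, and both prenyl groups must end on carbon, not oxygen. Of the five oxygen substituents only the one on C3 is methylated, so this methyl group is best brought in with a building block, and no step may methylate or demethylate a phenol. A prenyl group next to a phenol cyclises to a 2,2-dimethylchroman or adds solvent under strong acid and is saturated by hydrogenation, and the catechol and the phloroglucinol ring oxidise in air under base. The enabling feature appears when C4–C4a and O1–C2 are cut: ring A becomes 2,4-diprenylphloroglucinol, whose single unsubstituted carbon (the future C4a) lies on a mirror plane between two equivalent hydroxyls (the future O1 and 5-OH). Acylation can occur only there, and closure onto either hydroxyl gives the same chromone.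

## Retrosynthesis

**13 to 12.** Only the two O–CH2 bonds of the ring B methoxymethyl (MOM) ethers are cut. The catechol is masked because free it would compete for the acylating species and is prone to oxidation. MOM is preferred to benzyl, whose hydrogenolysis would saturate the prenyl groups, and to methyl, which could not be told from the C3 ether. The ring A hydroxyls stay free because the key step needs them. The forward reaction must be a dilute-acid deprotection mild enough to leave two prenyl groups beside free phenols intact.

**12 to 3 and 9.** C4–C4a and O1–C2 are cut, dividing the 30-carbon chromone 12 into two 16-carbon pieces: the unprotected triol 3 and the α-methoxy β-ketoester 9. The neighbouring cut at C2–C3 (Allan–Robinson logic) would need a prenylated acylphloroglucinol and a per-acylation and deacylation sequence. Cutting the prenyl C–C bonds last would put a poorly selective alkylation on the finished flavone. Here the symmetry of 3 removes every regiochemical question, and the C3 methoxy group arrives in 9. The forward reaction must acylate a hindered but very nucleophilic ring carbon without acid. It should pass through the acylketene 10 and the 2-hydroxyaryl 1,3-diketone 11, which closes ring C in the same operation.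

**3 to 1 and 2.** The two aryl–CH2 bonds are cut, leading to phloroglucinol (1) and prenyl bromide (2). After the first C-prenylation the two remaining ring carbons are equivalent, so 3 is the only aromatic di-C-prenyl isomer possible. The forward reaction is a statistical phenolate C-alkylation whose by-products are accepted because both reagents are cheap and this is the first step.

**9 to 6 and 7.** The bond between the methoxy-bearing carbon and the aroyl carbon is cut, giving acid 6 and ethyl methoxyacetate (7). The acid is activated as the acyl imidazolide 8 rather than as the acid chloride, whose formation liberates HCl and would endanger the MOM ethers. The forward reaction is C-acylation of an ester enolate.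

**6 to 4.** The MOM groups are removed retrosynthetically to give 3,4-dihydroxybenzoic acid (4). In the forward sense the carboxyl group is alkylated as well, and the resulting methoxymethyl ester 5 is saponified in the same flask.

## Roads not taken

**Alternative 1:** C4 is supplied by carbon monoxide, and the cuts fall at C4a–C4 and C4–C3.
- Forward key step: the ring A iodide A1 (2-iodo-1,3,5-tris(methoxymethoxy)-4,6-bis(3-methylbut-2-enyl)benzene), CO and the enolate of the ring B ketone A2 (1-[3,4-bis(methoxymethoxy)phenyl]-2-methoxyethanone) are joined under Pd(dba)2 (zerovalent palladium) and a wide-bite-angle bisphosphine to give the open diketone A3. No ring closes; acid would then remove all MOM groups and cyclodehydrate to 13.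
- Merits: the C–C bonds form well below 100 °C, which is gentler on prenyl and MOM groups than a 220–240 °C melt. In this respect it is the better plan. A3 also has the right oxidation level for closure.
- Weak points: A1 is an electron-rich iodide flanked by two alkoxy groups, so oxidative addition and acyl transfer are slow, and direct (non-carbonylative) arylation and O-acylation of the enolate compete. A1 must itself be made from 3 by triple protection and iodination. The end-game must strip five MOM groups from a ring bearing two prenyl groups, a longer acid exposure than the chosen route requires.
- Comparison: about eight or nine operations against five, with three extra protecting groups. The chosen plan sets against the milder coupling its use of unprotected 3 and ring closure in the bond-forming step.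

**Alternative 2:** Ring A itself is cut (C8–C8a, C6–C7, C4a–C8a).
- Forward key step: cyclobutenone A4 (3-ethoxy-2-(3-methylbut-2-enyl)cyclobut-2-en-1-one) is heated in toluene with siloxyalkyne A5 (triisopropyl[(5-methylhex-4-en-1-yn-1-yl)oxy]silane). A4 opens to a vinylketene, adds A5, and the adduct opens and electrocyclises (Danheiser benzannulation) to phenol A6.
- Merits: both prenyl groups are placed without any statistical alkylation, and all three ring A oxygens are differentiated. On regiochemical purity of ring A it is superior to step 1 of the chosen route.
- Weak points: the differentiation is wasted on a symmetric ring A. A4 and A5 each need several steps. Ring C is not addressed at all. The ethyl ether would end at C5 and have to be cleaved beside the C3 methyl ether and two prenyl groups, which Lewis acidic dealkylation does not tolerate.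
- Comparison: at least twice the length of the chosen route. The chosen plan answers its advantage by accepting one modest, cheap first step.

**Alternative 3:** The aryl–CH2 bonds at C6 and C8 are traced to allyl ethers.
- Forward key step: the bis(allyl) ether A7 (5,7-bis(allyloxy)-2-[3,4-bis(methoxymethoxy)phenyl]-3-methoxychromen-4-one) is heated near 190 °C in N,N-diethylaniline and rearranges twice to A8. Cross-metathesis with 2-methylbut-2-ene (second-generation Grubbs catalyst) would then give 12.
- Merits: the C–C bonds form by sigmatropy and cannot end on oxygen. The 5-O-allyl group can only reach C6, and the 7-O-allyl group reaches C8, or C6 followed by a para shift of the other, so both paths converge. The flavone core comes from plain phloroglucinol, the best-precedented substrate. It is more predictable than step 1 and needs a lower temperature than step 4.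
- Weak points: allyl must be used because a prenyl ether would deliver the reversed 1,1-dimethylallyl group. This costs a double cross-metathesis and an allylation of the chelated 5-OH.
- Comparison: about two steps longer. The chosen plan sets brevity and the absence of any post-annulation C–C bond formation against this road's greater predictability.

Key step: step 4

## Route

Remark: 13 has no stereogenic element. Compounds 9 and 11 are racemic at the methoxy-bearing carbon and enolisable, which is immaterial because this carbon becomes sp2 C3 of ring C. MOMCl, CDI and LiN(SiMe3)2 (THF solution) are used as purchased.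

Step 1
Reactants: 1 phloroglucinol (benzene-1,3,5-triol); 2 prenyl bromide (1-bromo-3-methylbut-2-ene, 2.1 equiv)
Product: 3 2,4-bis(3-methylbut-2-enyl)benzene-1,3,5-triol (2,4-diprenylphloroglucinol)
Conditions: KOH (aq., 2.2 equiv), H2O, Ar, 0 °C to rt; chromatography
Reagents that add atoms: none
Why: Nuclear (C-) prenylation of the phloroglucinol phenolate: in water the phenolate oxygens are hydrogen-bonded, so the allylic bromide is taken up at ring carbon, and after the first prenylation the two remaining carbons are equivalent, so 3 is the only aromatic di-C-prenyl isomer. Mono-, tri- and geminally prenylated material is expected and is removed by chromatography, which is acceptable for a first step on two inexpensive reagents.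

Step 2
Reactants: 4 3,4-dihydroxybenzoic acid
Product: 6 3,4-bis(methoxymethoxy)benzoic acid, via methoxymethyl ester 5 (not isolated)
Conditions: MOMCl (3.5 equiv), i-Pr2NEt, DMF, 0 °C to rt; then NaOH (aq.), MeOH, rt; then cold HCl (aq.) to pH 4
Reagents that add atoms: chloromethyl methyl ether (MOMCl), COCCl; sodium hydroxide (its oxygen ends in the carboxyl group), [Na+].[OH-]
Why: Exhaustive O-alkylation with the acetal chloride protects both phenols and esterifies the carboxylate to 5; hydroxide then cleaves only the activated methoxymethyl ester, since aryl MOM ethers are inert to base and survive a brief cold acidification to pH 4.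

Step 3
Reactants: 6 3,4-bis(methoxymethoxy)benzoic acid; 7 ethyl methoxyacetate (3.3 equiv)
Product: 9 ethyl 3-[3,4-bis(methoxymethoxy)phenyl]-2-methoxy-3-oxopropanoate (racemic), via acyl imidazolide 8 (not isolated)
Conditions: CDI, THF, rt; then added to 7 / LiN(SiMe3)2 (3.2 equiv), THF, −78 to −20 °C; AcOH quench
Reagents that add atoms: none
Why: Crossed Claisen-type C-acylation of a lithium ester enolate by an acyl imidazolide; carbonyldiimidazole activates the acid under neutral conditions that spare the MOM ethers. Three equivalents of enolate are used because one is consumed by the imidazole released on activation and one by the acidic β-ketoester product, whose deprotonation also prevents a second acylation.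

Step 4
Reactants: 3 2,4-bis(3-methylbut-2-enyl)benzene-1,3,5-triol; 9 ethyl 3-[3,4-bis(methoxymethoxy)phenyl]-2-methoxy-3-oxopropanoate (1.5–2 equiv)
Product: 12 2-[3,4-bis(methoxymethoxy)phenyl]-5,7-dihydroxy-3-methoxy-6,8-bis(3-methylbut-2-enyl)chromen-4-one (3',4'-bis-O-methoxymethyl broussoflavonol B), via acylketene 10 (not isolated), via aryl diketone 11 (not isolated)
Conditions: neat melt (a little Ph2O if needed), Ar, base-washed glass, 220–240 °C (microwave or preheated bath), 5–15 min, EtOH and H2O vented
Reagents that add atoms: none
Why: This is the acid-free thermal Simonis-type chromone synthesis (Mentzer pyrocondensation), the reaction by which phloroglucinol and ethyl aroylacetates give 5,7-dihydroxyflavones. The enol of 9 loses ethanol through a six-centre elimination to the α-oxoketene 10, whose ketene carbon is attacked by the single unsubstituted, doubly hydroxyl-activated ring carbon of 3 to give the chelated 2-hydroxyaryl 1,3-diketone 11 (C4–C4a); acylation at a phenol oxygen is reversible at this temperature because aryl β-ketoesters re-form the ketene, so material drains into the C-acyl product. One ortho hydroxyl of 11 then adds to the aryl ketone in a 6-exo-trig closure and the hemiketal loses water to give the aromatic pyranone (O1–C2), as in the last stage of a Baker–Venkataraman flavone synthesis. No stereocenter is formed. Regioselectivity needs no control, because the acylated carbon is the only free position of 3 and its two flanking hydroxyls are related by the mirror plane of the triol, so either closure places the prenyl groups at C6 and C8. Chromone rather than coumarin formation is secured by the absence of acid, which leaves the electron-rich aryl ketone unactivated toward Pechmann-type hydroxyalkylation while the ketene carbon is by far the strongest electrophile present. The ketoester is used in excess because water from the closure can hydrolyse some ketene to a β-keto acid that decarboxylates, and the short heating under argon limits the exposure of the prenyl and MOM groups, which tolerate neutral heat but not acid.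

Step 5
Reactants: 12 2-[3,4-bis(methoxymethoxy)phenyl]-5,7-dihydroxy-3-methoxy-6,8-bis(3-methylbut-2-enyl)chromen-4-one
Product: 13 broussoflavonol B (2-(3,4-dihydroxyphenyl)-5,7-dihydroxy-3-methoxy-6,8-bis(3-methylbut-2-enyl)chromen-4-one)
Conditions: HCl (aq., 3 M, 10 vol%), MeOH, Ar, 40–45 °C; NaHCO3 (aq.) quench at full conversion
Reagents that add atoms: none
Why: Acid-catalysed transacetalisation of the two aryl MOM ethers to methanol (released as dimethoxymethane), a deprotection widely used on C-prenylated flavonoids; the C3 methyl ether is inert to dilute acid, and low temperature, short time and prompt neutralisation should keep the prenyl groups from cyclising onto the neighbouring phenols.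

## Compound list

1 | phloroglucinol (benzene-1,3,5-triol) | Oc1cc(O)cc(O)c1 | starting material
2 | prenyl bromide (1-bromo-3-methylbut-2-ene) | CC(C)=CCBr | starting material
3 | 2,4-bis(3-methylbut-2-enyl)benzene-1,3,5-triol | CC(C)=CCc1c(O)cc(O)c(CC=C(C)C)c1O | intermediate
4 | 3,4-dihydroxybenzoic acid | O=C(O)c1ccc(O)c(O)c1 | starting material
5 | methoxymethyl 3,4-bis(methoxymethoxy)benzoate | COCOC(=O)c1ccc(OCOC)c(OCOC)c1 | intermediate (not isolated)
6 | 3,4-bis(methoxymethoxy)benzoic acid | O=C(O)c1ccc(OCOC)c(OCOC)c1 | intermediate
7 | ethyl methoxyacetate | CCOC(=O)COC | starting material
8 | [3,4-bis(methoxymethoxy)phenyl](imidazol-1-yl)methanone | O=C(c1ccc(OCOC)c(OCOC)c1)n1ccnc1 | intermediate (not isolated)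
9 | ethyl 3-[3,4-bis(methoxymethoxy)phenyl]-2-methoxy-3-oxopropanoate (racemic) | CCOC(=O)C(OC)C(=O)c1ccc(OCOC)c(OCOC)c1 | intermediate
10 | 3-[3,4-bis(methoxymethoxy)phenyl]-2-methoxyprop-1-ene-1,3-dione (acylketene) | COC(=C=O)C(=O)c1ccc(OCOC)c(OCOC)c1 | intermediate (not isolated)
11 | 1-[3,4-bis(methoxymethoxy)phenyl]-2-methoxy-3-[2,4,6-trihydroxy-3,5-bis(3-methylbut-2-enyl)phenyl]propane-1,3-dione (racemic) | COC(C(=O)c1ccc(OCOC)c(OCOC)c1)C(=O)c1c(O)c(CC=C(C)C)c(O)c(CC=C(C)C)c1O | intermediate (not isolated)
12 | 2-[3,4-bis(methoxymethoxy)phenyl]-5,7-dihydroxy-3-methoxy-6,8-bis(3-methylbut-2-enyl)chromen-4-one | COc1c(-c2ccc(OCOC)c(OCOC)c2)oc2c(CC=C(C)C)c(O)c(CC=C(C)C)c(O)c2c1=O | intermediate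
13 | broussoflavonol B | COc1c(-c2ccc(O)c(O)c2)oc2c(CC=C(C)C)c(O)c(CC=C(C)C)c(O)c2c1=O | target

## Step count and risks

Total step count: 5. Longest linear sequence: 4 steps (steps 2, 3, 4 and 5, from 4); step 1 is a one-step branch.

**Step 4 (key step).**
- Risk: the ketene may be diverted before it is captured at carbon, by dimerisation of 10, by hydrolysis with the water of condensation followed by decarboxylation, or because the α-substituted ester forms the ketene slowly. Each of these prolongs heating, and prolonged heating of a phenolic melt invites MOM transfer and thermal cyclisation of prenyl groups onto the ortho phenols. A more ketene-labile ester would lower the onset of ketene formation but not that of the final cyclodehydration, so it is not counted as a remedy.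
- Fallback: ring C is built from the C2–C3 side instead, with no ketene and no melt of the free triol. It sets out from 1, 2 and 6 and comes back at 12. Houben–Hoesch acylation of 1 with methoxyacetonitrile (ZnCl2, HCl, Et2O, then aqueous hydrolysis) gives 1-(2,4,6-trihydroxyphenyl)-2-methoxyethanone F1. Nuclear prenylation of F1 with 2 in cold aqueous KOH, where the acyl group blocks one ring carbon and tempers the ring, gives 1-[2,4,6-trihydroxy-3,5-bis(3-methylbut-2-enyl)phenyl]-2-methoxyethanone F2. Acid 6 is dehydrated with DCC to 3,4-bis(methoxymethoxy)benzoic anhydride F3. Allan–Robinson condensation of F2 with F3 (Et3N, heat), followed by saponification of surplus O-aroyl groups with KOH in aqueous methanol, returns 12.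

**Step 1.**
- Risk: poor control over the degree and site of alkylation. The phenolate is ambident and each prenyl group raises the ring's nucleophilicity, so over-alkylation, geminal (dearomatising) alkylation and O-alkylation drain material. The electron-rich triol also oxidises in alkali if air is admitted.
- Fallback: the prenyl groups are installed after the annulation. It sets out from 1 and 9 and comes back at 12. The thermal condensation of step 4 is run on 1 itself, its best-precedented substrate, to give 2-[3,4-bis(methoxymethoxy)phenyl]-5,7-dihydroxy-3-methoxychromen-4-one F4. The two prenyl groups are then introduced at C6 and C8 by nuclear prenylation with 2 (NaOMe, MeOH), with mono- and O-prenylated material separated.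

**Step 5.**
- Risk: acid-promoted loss of prenyl integrity. Protonation of the trisubstituted alkene gives a tertiary cation that is trapped by the ortho phenol (chroman formation) or by solvent, in competition with MOM cleavage.
- Fallback: deprotection is moved in front of the annulation. It sets out from 9 (with 3) and comes back at 13. Compound 9 is treated with aqueous HCl in THF, where no prenyl group is present, to give ethyl 3-(3,4-dihydroxyphenyl)-2-methoxy-3-oxopropanoate F5. F5 is then condensed thermally with 3 as in step 4 to give 13 directly; acylation of the free catechol oxygens by the ketene is reversible at that temperature, as it is for the ring A phenols.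

## Further compounds

F1 | step 4 | 1-(2,4,6-trihydroxyphenyl)-2-methoxyethanone | COCC(=O)c1c(O)cc(O)cc1O
F2 | step 4 | 1-[2,4,6-trihydroxy-3,5-bis(3-methylbut-2-enyl)phenyl]-2-methoxyethanone | COCC(=O)c1c(O)c(CC=C(C)C)c(O)c(CC=C(C)C)c1O
F3 | step 4 | 3,4-bis(methoxymethoxy)benzoic anhydride | COCOc1ccc(C(=O)OC(=O)c2ccc(OCOC)c(OCOC)c2)cc1OCOC
F4 | step 1 | 2-[3,4-bis(methoxymethoxy)phenyl]-5,7-dihydroxy-3-methoxychromen-4-one | COc1c(-c2ccc(OCOC)c(OCOC)c2)oc2cc(O)cc(O)c2c1=O
F5 | step 5 | ethyl 3-(3,4-dihydroxyphenyl)-2-methoxy-3-oxopropanoate (racemic) | CCOC(=O)C(OC)C(=O)c1ccc(O)c(O)c1
A1 | alternative 1 | 2-iodo-1,3,5-tris(methoxymethoxy)-4,6-bis(3-methylbut-2-enyl)benzene | COCOc1c(I)c(OCOC)c(CC=C(C)C)c(OCOC)c1CC=C(C)C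
A2 | alternative 1 | 1-[3,4-bis(methoxymethoxy)phenyl]-2-methoxyethanone | COCC(=O)c1ccc(OCOC)c(OCOC)c1
A3 | alternative 1 | 1-[3,4-bis(methoxymethoxy)phenyl]-2-methoxy-3-[2,4,6-tris(methoxymethoxy)-3,5-bis(3-methylbut-2-enyl)phenyl]propane-1,3-dione (racemic) | COC(C(=O)c1ccc(OCOC)c(OCOC)c1)C(=O)c1c(OCOC)c(CC=C(C)C)c(OCOC)c(CC=C(C)C)c1OCOC
A4 | alternative 2 | 3-ethoxy-2-(3-methylbut-2-enyl)cyclobut-2-en-1-one | CCOC1=C(CC=C(C)C)C(=O)C1
A5 | alternative 2 | triisopropyl[(5-methylhex-4-en-1-yn-1-yl)oxy]silane | CC(C)=CCC#CO[Si](C(C)C)(C(C)C)C(C)C
A6 | alternative 2 | 5-ethoxy-2,4-bis(3-methylbut-2-enyl)-3-(triisopropylsilyloxy)phenol | CCOc1cc(O)c(CC=C(C)C)c(O[Si](C(C)C)(C(C)C)C(C)C)c1CC=C(C)C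
A7 | alternative 3 | 5,7-bis(allyloxy)-2-[3,4-bis(methoxymethoxy)phenyl]-3-methoxychromen-4-one | COc1c(-c2ccc(OCOC)c(OCOC)c2)oc2cc(OCC=C)cc(OCC=C)c2c1=O
A8 | alternative 3 | 6,8-diallyl-2-[3,4-bis(methoxymethoxy)phenyl]-5,7-dihydroxy-3-methoxychromen-4-one | COc1c(-c2ccc(OCOC)c(OCOC)c2)oc2c(CC=C)c(O)c(CC=C)c(O)c2c1=O
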